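C1 bears OMe, C2 is =CH, C3 is =C and carries C7H2OBz, C4 bears OH, C5 bears OBz, C6 bears OH; the cyclohexene is the only ring to build.
Enabling feature: without Me and Bz, the carbinol tetrad C1–C6–C5–C4 (cis, trans, cis; O1/O6 on one face, O4/O5 on the other) has a C2 axis through the midpoints of C5–C6 and C2=C3, and the cis alkene C2=C3 lies between two carbinols.
Cuts: the O5 and O7 esters and the O1 methyl ether first, then C1–C2 and C3–C4 together. This leaves a four-carbon dialdehyde (C1, C6, C5, C4) with homotopic carbonyls and a three-carbon alkyne (C2, C3, C7).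
Forward: a divalent-titanium complex of the silylated propargyl ether is stitched across the dialdehyde, so the ring arises in one operation. Desilylation, an O4/O7 silylene bridge, O1 methylation, unmasking and O7/O5 benzoylation follow.
Stereochemistry: C5 and C6 come from D-tartaric acid; C4 and C1 are created in the annulation, each by Felkin–Anh addition anti to the adjacent dioxolane C–O bond; no centre is inverted afterwards.
Key step: step 3

Assumption: 3-(trimethylsilyl)prop-2-yn-1-ol and dimethyl 2,3-O-isopropylidene-D-tartrate are taken as catalogue chemicals. Stereodescriptors of the ring intermediates refer to the C1–C7 numbering above.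

Step 1
Reactants: 1 3-(trimethylsilyl)prop-2-yn-1-ol
Product: 2 3-(tert-butyldimethylsilyloxy)-1-(trimethylsilyl)prop-1-yne
Conditions: TBSCl, imidazole, CH2Cl2, 0 °C → rt
Reagents that add atoms: tert-butyldimethylsilyl chloride (TBSCl), CC(C)(C)[Si](C)(C)Cl
Why: Imidazole-promoted O-silylation of a primary alcohol; the bulky, weakly basic silyl ether is chosen because it is a poor leaving group and a poor ligand for titanium in step 3.

Step 2
Reactants: 3 dimethyl (4S,5S)-2,2-dimethyl-1,3-dioxolane-4,5-dicarboxylate (dimethyl 2,3-O-isopropylidene-D-tartrate)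
Product: 4 (4S,5S)-2,2-dimethyl-1,3-dioxolane-4,5-dicarbaldehyde
Conditions: i-Bu2AlH (2.1 equiv), toluene, −78 °C; MeOH, then aq potassium sodium tartrate; extract, dry by toluene azeotrope over 4 Å sieves, use the same day
Reagents that add atoms: none
Why: Partial ester reduction, in which each ester stops at the aluminium hemiacetal at −78 °C and releases the aldehyde only on work-up; the two stereocentres are not at risk because the trans-dioxolane is the more stable epimer.

Step 3
Reactants: 2 3-(tert-butyldimethylsilyloxy)-1-(trimethylsilyl)prop-1-yne; 4 (4S,5S)-2,2-dimethyl-1,3-dioxolane-4,5-dicarbaldehyde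
Product: 7 (1S,4R,5R,6R)-3-[(tert-butyldimethylsilyloxy)methyl]-5,6-O-isopropylidene-2-(trimethylsilyl)cyclohex-2-ene-1,4,5,6-tetrol, via alkyne–Ti(OiPr)2 complex 5 (not isolated), via Ti(OiPr)2 oxametallacyclopentene aldehyde 6 (not isolated)
Conditions: 2 (1.1 equiv), Ti(OiPr)4 (1.05 equiv), i-PrMgCl (2.1 equiv), Et2O, −78 → −50 °C, 2 h; cannulated slowly into 4 (1.0 equiv, 0.01 M, Et2O–THF), −78 °C; → −20 °C; sat. aq NH4Cl
Reagents that add atoms: titanium tetraisopropoxide, Ti(OiPr)4, CC(C)O[Ti](OC(C)C)(OC(C)C)OC(C)C (its Ti(OiPr)2 unit is carried only in 5 and 6 and is lost on work-up; 7 itself gains nothing but hydrogen)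
Why: Proposed new method: ligand exchange of (η2-propene)Ti(OiPr)2, formed from Ti(OiPr)4 and two i-PrMgCl, with 2 gives complex 5; one of the two homotopic carbonyls of 4 inserts into the Ti–C bond remote from silicon (C3–C4) to give metallacycle 6, and its remaining α-silyl alkenyl–titanium bond then adds to the tethered carbonyl (C2–C1) before hydrolysis releases 7. The closest known reaction type is the coupling of such divalent-titanium alkyne complexes with a single aldehyde, followed by protonolysis or iodinolysis of the surviving alkenyl–titanium bond; a second carbonyl addition at that bond is the new element and is counted on only because it is intramolecular. The cyclohexene closes in a 6-exo-trig mode, and the cis-1,2-dimetallated alkene guarantees that C1 and C4 end up cis on C2=C3. C4 is set by Felkin–Anh attack anti to the C5–O bond of the weakly chelating dioxolane (1,2-anti, which is O4 cis to O5 once the ring exists); C1 is set in the closure, where the equatorial C6–O bond is held antiperiplanar to the forming C1–C2 bond and the Felkin rotamer with the carbonyl oxygen next to C5 leads to a pseudoaxial O1 cis to O6. O1 and O4 finish on opposite faces and so cannot both be carried by one titanium, and the boat that a titanium-bridged closure to the unwanted 1,4-cis diol would need is forbidden by the trans-fused dioxolane, so an open transition state with the carbonyl activated by the ClMgOiPr already in the flask is expected. The step needs 1:1 annulation in place of 2:1 addition or oligomerisation: C2 symmetry makes either order of insertion give the same ring, and slow inverse addition at high dilution keeps 5 scarce while 6 closes.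

Step 4
Reactants: 7 (1S,4R,5R,6R)-3-[(tert-butyldimethylsilyloxy)methyl]-5,6-O-isopropylidene-2-(trimethylsilyl)cyclohex-2-ene-1,4,5,6-tetrol
Product: 8 (1R,4R,5R,6R)-3-(hydroxymethyl)-5,6-O-isopropylidenecyclohex-2-ene-1,4,5,6-tetrol
Conditions: Bu4NF (4 equiv), THF, rt → 50 °C
Reagents that add atoms: none
Why: Fluoride first cleaves the O7 silyl ether; the freed hydroxymethyl group (cis to silicon across C2=C3) and the adjacent C1 hydroxyl then assist attack at the vinylic silicon (hydroxyl-assisted protodesilylation of a vinylsilane via a pentacoordinate silicate, Brook-type C-to-O shift), so C2–H forms with retention and no stereocentre is touched.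

Step 5
Reactants: 8 (1R,4R,5R,6R)-3-(hydroxymethyl)-5,6-O-isopropylidenecyclohex-2-ene-1,4,5,6-tetrol
Product: 9 (1R,4R,5S,6R)-4,7-O-(di-tert-butylsilanediyl)-3-(hydroxymethyl)-5,6-O-isopropylidenecyclohex-2-ene-1,4,5,6-tetrol (only O1–H free)
Conditions: t-Bu2Si(OTf)2 (1.05 equiv), 2,6-lutidine, DMF, −40 → 0 °C
Reagents that add atoms: di-tert-butylsilyl bis(trifluoromethanesulfonate), CC(C)(C)[Si](OS(=O)(=O)C(F)(F)F)(OS(=O)(=O)C(F)(F)F)C(C)(C)C
Why: Cyclic silylene protection of a 1,3-diol, in which primary O7 is silylated first and the second Si–O bond can close only to O4 (six-membered ring, as in 4,6-O-silylene galactopyranosides), leaving O1 as the sole free hydroxyl, while the basic medium avoids the acid-catalysed drift of the strained trans-fused acetonide to the cis O1/O6 or O4/O5 pairs that an acetal exchange would invite.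

Step 6
Reactants: 9 (1R,4R,5S,6R)-4,7-O-(di-tert-butylsilanediyl)-3-(hydroxymethyl)-5,6-O-isopropylidenecyclohex-2-ene-1,4,5,6-tetrol
Product: 10 1-O-methyl ether of 9, (1R,4R,5S,6R)
Conditions: NaH, MeI, THF, 0 °C → rt
Reagents that add atoms: iodomethane (MeI), CI
Why: Williamson etherification of the single free alkoxide; silylene and acetonide tolerate these conditions, and the O1 alkoxide lies on the face opposite to O4 and cannot reach the bridging silicon, so no silyl migration is expected.

Step 7
Reactants: 10 1-O-methyl-4,7-O-(di-tert-butylsilanediyl)-5,6-O-isopropylidene derivative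
Product: 12 (1R,4R,5R,6S)-3-(hydroxymethyl)-1-O-methylcyclohex-2-ene-1,4,5,6-tetrol, via diol acetonide 11 (not isolated)
Conditions: HF·pyridine, THF, 0 °C; then 1 M aq HCl, same flask, rt; solid NaHCO3, evaporate, chromatograph
Reagents that add atoms: none
Why: Fluoride-mediated Si–O cleavage of the silylene is fast, and the trans-fused isopropylidene acetal is among the most acid-labile acetonides, so dilute aqueous acid completes the unmasking (acetal hydrolysis) without ionising the allylic C1–OMe or C4–OH bonds, whose cations are destabilised by the neighbouring oxygens.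

Step 8
Reactants: 12 (1R,4R,5R,6S)-3-(hydroxymethyl)-1-O-methylcyclohex-2-ene-1,4,5,6-tetrol
Product: 14 [(3R,4R,5R,6R)-5-(benzoyloxy)-4,6-dihydroxy-3-methoxycyclohex-1-en-1-yl]methyl benzoate (CNP0349013.4), via 7-O-monobenzoate 13 (not isolated)
Conditions: BzCl (2.1 equiv), Ph2BOCH2CH2NH2 (10 mol %), i-Pr2NEt (2.5 equiv), MeCN, 0 °C → rt
Reagents that add atoms: benzoyl chloride (BzCl), O=C(Cl)c1ccccc1
Why: Borinic-acid-catalysed regioselective acylation, in which the diphenylborinate binds the O4/O7 1,3-diol and the cis O4/O5 1,2-diol as tetracoordinate adducts that are acylated at primary O7 and at equatorial O5 respectively (the same axial–equatorial–equatorial triol pattern as a rhamnopyranoside, which reacts at O3), while pseudoaxial O4 and O6, which has no cis hydroxyl partner, stay free.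

Compound list
1 | 3-(trimethylsilyl)prop-2-yn-1-ol | C[Si](C)(C)C#CCO | starting material
2 | 3-(tert-butyldimethylsilyloxy)-1-(trimethylsilyl)prop-1-yne | C[Si](C)(C)C#CCO[Si](C)(C)C(C)(C)C | intermediate
3 | dimethyl (4S,5S)-2,2-dimethyl-1,3-dioxolane-4,5-dicarboxylate | COC(=O)[C@H]1OC(C)(C)O[C@@H]1C(=O)OC | starting material
4 | (4S,5S)-2,2-dimethyl-1,3-dioxolane-4,5-dicarbaldehyde | O=C[C@H]1OC(C)(C)O[C@@H]1C=O | intermediate
5 | (η2-alkyne)Ti(OiPr)2 complex of 2, drawn as the titanacyclopropene | C[Si](C)(C)C1=C(CO[Si](C)(C)C(C)(C)C)[Ti]1(OC(C)C)OC(C)C | intermediate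
6 | 2,2-diisopropoxy-1-oxa-2-titanacyclopent-3-ene: Ti bonded to O4 and to C2 (which also bears SiMe3), C3 bears CH2OTBS, C4 bears the dioxolane that carries the free C1 aldehyde; C4–O anti (Felkin) to C5–O | O=C[C@H]1OC(C)(C)O[C@@H]1[C@@H]2O[Ti](OC(C)C)(OC(C)C)C([Si](C)(C)C)=C2CO[Si](C)(C)C(C)(C)C | intermediate
7 | (1S,4R,5R,6R)-3-[(tert-butyldimethylsilyloxy)methyl]-5,6-O-isopropylidene-2-(trimethylsilyl)cyclohex-2-ene-1,4,5,6-tetrol (O1 cis to O6, O5 trans to O6, O4 cis to O5) | O[C@@H]1C([Si](C)(C)C)=C(CO[Si](C)(C)C(C)(C)C)[C@@H](O)[C@H]2OC(C)(C)O[C@H]12 | intermediate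
8 | (1R,4R,5R,6R)-3-(hydroxymethyl)-5,6-O-isopropylidenecyclohex-2-ene-1,4,5,6-tetrol | O[C@@H]1C=C(CO)[C@@H](O)[C@H]2OC(C)(C)O[C@H]12 | intermediate
9 | (1R,4R,5S,6R)-4,7-O-(di-tert-butylsilanediyl) derivative of 8 | O[C@@H]1C=C2CO[Si](C(C)(C)C)(C(C)(C)C)O[C@H]2[C@H]3OC(C)(C)O[C@H]13 | intermediate
10 | (1R,4R,5S,6R)-1-O-methyl ether of 9 | CO[C@@H]1C=C2CO[Si](C(C)(C)C)(C(C)(C)C)O[C@H]2[C@H]3OC(C)(C)O[C@H]13 | intermediate
11 | (1R,4R,5R,6R)-3-(hydroxymethyl)-5,6-O-isopropylidene-1-O-methylcyclohex-2-ene-1,4,5,6-tetrol | CO[C@@H]1C=C(CO)[C@@H](O)[C@H]2OC(C)(C)O[C@H]12 | intermediate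
12 | (1R,4R,5R,6S)-3-(hydroxymethyl)-1-O-methylcyclohex-2-ene-1,4,5,6-tetrol | CO[C@@H]1C=C(CO)[C@@H](O)[C@@H](O)[C@@H]1O | intermediate
13 | (1R,4R,5R,6S)-7-O-benzoate of 12 | CO[C@@H]1C=C(COC(=O)c2ccccc2)[C@@H](O)[C@@H](O)[C@@H]1O | intermediate
14 | [(3R,4R,5R,6R)-5-(benzoyloxy)-4,6-dihydroxy-3-methoxycyclohex-1-en-1-yl]methyl benzoate | CO[C@@H]1C=C(COC(=O)c2ccccc2)[C@@H](O)[C@@H](OC(=O)c2ccccc2)[C@@H]1O | target

Total step count: 8. Longest linear sequence: 7 steps (3 → 14, and equally 1 → 14).

Steps most likely to fail

Step 3. The alkenyl–titanium bond left in 6 may add to the tethered aldehyde too slowly. A second molecule of 5, hydride transfer from isopropoxide, or oligomerisation could then consume the free carbonyl first. β-Elimination of the silyloxy group from 5 and poor facial selectivity at either carbonyl are further ways to lose material.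

The fallback uses known chemistry and closes the ring by olefin metathesis at C2=C3; it sets out from 4. Commercial 2-bromoprop-2-en-1-ol is silylated (TBSCl, imidazole) to (2-bromoallyloxy)(tert-butyl)dimethylsilane F1. Bromine–lithium exchange (t-BuLi, Et2O, −78 °C) gives the alkenyllithium F2. This is added to an excess of 4 so that only one carbonyl reacts, giving the hydroxy aldehyde F3 (C3–C4 bond, Felkin–Anh). CH2=CHMgBr (THF, −78 °C) then adds to the second carbonyl to give the 1,7-diene-3,6-diol F4, whose diastereomers are separated at this stage. Ring-closing metathesis with the second-generation Grubbs catalyst (CH2Cl2, reflux) gives the 7-O-silyl cyclohexenediol F5. Bu4NF in THF removes the silyl ether to give triol 8, where the route is rejoined.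

Step 2. Over-reduction past the aldehyde stage is one risk. Hydration and oligomerisation of the water-soluble dialdehyde during the aqueous work-up is another. Carry-over of aluminium residues would consume the titanium reagent of step 3.

The fallback is full reduction followed by anhydrous re-oxidation; it sets out from 3. LiAlH4 in THF reduces both esters to (4R,5R)-2,2-dimethyl-1,3-dioxolane-4,5-dimethanol F6. A double Swern oxidation ((COCl)2, DMSO, Et3N, CH2Cl2, −78 °C) follows, with a non-aqueous work-up (dilution with pentane–Et2O, filtration of the ammonium salt, concentration). This returns 4 free of water and of aluminium salts.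

Step 8. O5 may not be fully discriminated from O4 and O6 when two acylations are run in one flask, and benzoyl groups may migrate between neighbouring hydroxyls under the amine base.

The fallback places the two esters one at a time, the first under protecting-group control and the second through a stoichiometric tin acetal; it sets out from 10. HF·pyridine alone (THF, 0 °C) gives diol 11, which is now isolated. BzCl (1 equiv) with 2,4,6-collidine in CH2Cl2 at −20 °C esterifies the primary O7 while O5 and O6 are still masked, giving the 7-O-benzoyl acetonide F7. Aqueous AcOH (80%, 40 °C) removes the acetonide to give triol 13. Bu2SnO in refluxing toluene with removal of water forms the 4,5-O-dibutylstannylene acetal F8. BzCl at 0 °C then acylates its equatorial oxygen O5 to give 14.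

Further compounds
F1 | step 3 | (2-bromoallyloxy)(tert-butyl)dimethylsilane | C=C(Br)CO[Si](C)(C)C(C)(C)C
F2 | step 3 | 3-(tert-butyldimethylsilyloxy)prop-1-en-2-yllithium | [Li]C(=C)CO[Si](C)(C)C(C)(C)C
F3 | step 3 | hydroxy aldehyde, mono-adduct of F2 to 4, with the target configuration at C4, C5 and C6 | O=C[C@H]1OC(C)(C)O[C@@H]1[C@H](O)C(=C)CO[Si](C)(C)C(C)(C)C
F4 | step 3 | 1,7-diene-3,6-diol with 4,5-acetonide and a 2-(silyloxymethyl) group, with the target configuration at C1, C4, C5 and C6 | C=C[C@@H](O)[C@H]1OC(C)(C)O[C@@H]1[C@H](O)C(=C)CO[Si](C)(C)C(C)(C)C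
F5 | step 3 | 7-O-tert-butyldimethylsilyl ether of 8 | O[C@@H]1C=C(CO[Si](C)(C)C(C)(C)C)[C@@H](O)[C@H]2OC(C)(C)O[C@H]12
F6 | step 2 | (4R,5R)-2,2-dimethyl-1,3-dioxolane-4,5-dimethanol (2,3-O-isopropylidene-D-threitol) | OC[C@H]1OC(C)(C)O[C@@H]1CO
F7 | step 8 | 7-O-benzoate of 11 | CO[C@@H]1C=C(COC(=O)c3ccccc3)[C@@H](O)[C@H]2OC(C)(C)O[C@H]12
F8 | step 8 | 4,5-O-dibutylstannylene acetal of 13 | CO[C@@H]1C=C(COC(=O)c3ccccc3)[C@H]2O[Sn](CCCC)(CCCC)O[C@H]2[C@@H]1O
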